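**Strategy.** The plan disconnects the O1–O2 bond of the 1,2-dioxolane ring (O1–O2–C3–C4–C5). Both peroxide carbons are fully substituted, C3 (CH3, CH2CO2H) and C5 (CH3, C15 chain), so their C–O bonds can be set first as tertiary carbinols of a 1,3-diol, and alkoxyl radicals centred on them have no α-hydrogen to lose. In one operation, oxidation of a 1,3-bis(aminooxy) compound couples the two nitrogens to a seven-membered cyclic hyponitrite that expels N2 and contracts to the dioxolane, forming O1–O2 with both configurations retained. The precursor is an open-chain 3,5-bis(aminooxy)-3,5-dimethyldodecane: triisopropylsilyl ether on the two-carbon arm, PMB ether at the remote chain end.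

Key step: step 14

**Remarks**
- Ring locants of all dioxolane intermediates follow the target (C3 carries the two-carbon arm, C5 the long chain). C3 is labelled S while the arm ends in CH2O– and R once it ends in CHO or CO2H; only the CIP ranking of the arm changes, not the spatial arrangement.
- Alkoxides and the metalated sulfone are counted as the reactant they derive from and carry no number.
- Non-8-yn-1-ol, (3Z)-hex-3-en-1-ol and 1-phenyl-1H-tetrazole-5-thiol are assumed to be purchased.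
- Both (E)-3-methylallylic alcohols are made by alkyne carboalumination. Hydroalumination–iodination of but-2-yn-1-ol followed by cross-coupling would put the new chain cis to CH2OH and give the (Z)-isomer.

**Route**

Step 1
Reactants: 1 non-8-yn-1-ol
Product: 2 1-methoxy-4-[(non-8-yn-1-yloxy)methyl]benzene
Conditions: NaH, 4-methoxybenzyl chloride, Bu4NI (cat.), THF/DMF, 0 °C → rt
Reagents that add atoms: 4-methoxybenzyl chloride, COc1ccc(CCl)cc1
Why: Williamson etherification, in which NaH deprotonates the hydroxyl (far more acidic than the alkyne C–H) and the alkoxide displaces chloride from the benzylic halide.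

Step 2
Reactants: 2 1-methoxy-4-[(non-8-yn-1-yloxy)methyl]benzene
Product: 5 (2E)-10-[(4-methoxyphenyl)methoxy]-3-methyldec-2-en-1-ol, via alkenyl(dimethyl)alane 3 (not isolated), via lithium alkenylalanate 4 (not isolated)
Conditions: Me3Al, Cp2ZrCl2 (25 mol %), CH2Cl2, rt; evaporate; n-BuLi, hexane/THF, 0 °C; (CH2O)n, rt; aq. HCl work-up
Reagents that add atoms: trimethylaluminium, C[Al](C)C; formaldehyde (from paraformaldehyde), C=O
Why: Negishi carboalumination, in which Cp2ZrCl2-catalysed syn addition of CH3–Al across the terminal alkyne places aluminium on the terminal carbon and the derived alanate adds to formaldehyde with retention, so the (E)-3-methylallylic alcohol results.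

Step 3
Reactants: 5 (2E)-10-[(4-methoxyphenyl)methoxy]-3-methyldec-2-en-1-ol
Product: 6 [(2S,3S)-3-{7-[(4-methoxyphenyl)methoxy]heptyl}-3-methyloxiran-2-yl]methanol
Conditions: Ti(OiPr)4 (10 mol %), L-(+)-diethyl tartrate (12 mol %), t-BuOOH, 4 Å molecular sieves, CH2Cl2, −20 °C
Reagents that add atoms: tert-butyl hydroperoxide, CC(C)(C)OO
Why: Sharpless asymmetric epoxidation, in which the Ti(OiPr)4/L-(+)-tartrate catalyst delivers oxygen to one face of the allylic alcohol and, as for geraniol-type (E)-3-methylallylic alcohols, should give the (2S,3S)-epoxide, whose oxirane C3 becomes C5 of the target.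

Step 4
Reactants: 6 [(2S,3S)-3-{7-[(4-methoxyphenyl)methoxy]heptyl}-3-methyloxiran-2-yl]methanol
Product: 7 (3S)-10-[(4-methoxyphenyl)methoxy]-3-methyldecane-1,3-diol
Conditions: NaAlH2(OCH2CH2OMe)2, THF, 0 °C → rt; aq. NaOH work-up
Reagents that add atoms: none
Why: Regioselective epoxide reduction, in which hydride is delivered intramolecularly from the aluminium alkoxide of the 2,3-epoxy alcohol to C2, so the 1,3-diol forms and the tertiary C–O bond keeps its configuration.

Step 5
Reactants: 7 (3S)-10-[(4-methoxyphenyl)methoxy]-3-methyldecane-1,3-diol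
Product: 8 (3S)-10-[(4-methoxyphenyl)methoxy]-3-methyl-1,3-bis[(triethylsilyl)oxy]decane
Conditions: Et3SiOSO2CF3, 2,6-lutidine, CH2Cl2, −78 → 0 °C
Reagents that add atoms: triethylsilyl trifluoromethanesulfonate, CC[Si](CC)(CC)OS(=O)(=O)C(F)(F)F
Why: Silylation with a silyl triflate and a hindered pyridine base covers the primary and the tertiary hydroxyl together, the latter needing protection against retro-aldol cleavage and dehydration in the next two steps.

Step 6
Reactants: 8 (3S)-10-[(4-methoxyphenyl)methoxy]-3-methyl-1,3-bis[(triethylsilyl)oxy]decane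
Product: 9 (3S)-10-[(4-methoxyphenyl)methoxy]-3-methyl-3-[(triethylsilyl)oxy]decanal
Conditions: (COCl)2, DMSO, CH2Cl2, −78 → −40 °C; Et3N, −78 → 0 °C
Reagents that add atoms: none
Why: Swern oxidation applied directly to a silyl ether, in which the chlorodimethylsulfonium ion cleaves the unhindered primary triethylsilyl ether and the alkoxysulfonium ylide gives the aldehyde, while the tertiary silyl ether has no carbinol hydrogen and is too hindered to react.

Step 7
Reactants: 9 (3S)-10-[(4-methoxyphenyl)methoxy]-3-methyl-3-[(triethylsilyl)oxy]decanal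
Product: 10 (4S)-11-[(4-methoxyphenyl)methoxy]-4-methyl-4-[(triethylsilyl)oxy]undec-1-yne
Conditions: dimethyl (1-diazo-2-oxopropyl)phosphonate, K2CO3, MeOH, 0 °C → rt
Reagents that add atoms: dimethyl (1-diazo-2-oxopropyl)phosphonate, COP(=O)(OC)C(=[N+]=[N-])C(C)=O
Why: Ohira–Bestmann (Seyferth–Gilbert) homologation, in which the diazomethylphosphonate anion formed by methanolysis adds to the aldehyde and the alkylidene carbene rearranges to the terminal alkyne under carbonate conditions mild enough for the β-silyloxy aldehyde.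

Step 8
Reactants: 10 (4S)-11-[(4-methoxyphenyl)methoxy]-4-methyl-4-[(triethylsilyl)oxy]undec-1-yne
Product: 13 (2E,5S)-12-[(4-methoxyphenyl)methoxy]-3,5-dimethyl-5-[(triethylsilyl)oxy]dodec-2-en-1-ol, via alkenyl(dimethyl)alane 11 (not isolated), via lithium alkenylalanate 12 (not isolated)
Conditions: Me3Al, Cp2ZrCl2 (25 mol %), CH2Cl2, rt; evaporate; n-BuLi, hexane/THF, 0 °C; (CH2O)n, rt; aq. HCl work-up
Reagents that add atoms: trimethylaluminium, C[Al](C)C; formaldehyde (from paraformaldehyde), C=O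
Why: Negishi carboalumination and alanate hydroxymethylation as in step 2, the homopropargylic silyl ether being tolerated and the (E)-geometry following from syn addition.

Step 9
Reactants: 13 (2E,5S)-12-[(4-methoxyphenyl)methoxy]-3,5-dimethyl-5-[(triethylsilyl)oxy]dodec-2-en-1-ol
Product: 14 [(2R,3R)-3-{(2S)-9-[(4-methoxyphenyl)methoxy]-2-methyl-2-[(triethylsilyl)oxy]nonyl}-3-methyloxiran-2-yl]methanol
Conditions: Ti(OiPr)4 (10 mol %), D-(−)-diethyl tartrate (12 mol %), t-BuOOH, 4 Å molecular sieves, CH2Cl2, −20 °C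
Reagents that add atoms: tert-butyl hydroperoxide, CC(C)(C)OO
Why: Sharpless asymmetric epoxidation under reagent control, in which the D-(−)-tartrate catalyst attacks the face opposite to that used in step 3 and should give the (2R,3R)-epoxide, whose oxirane C3 becomes C3 of the target, the remote C5 centre not being expected to interfere.

Step 10
Reactants: 14 [(2R,3R)-3-{(2S)-9-[(4-methoxyphenyl)methoxy]-2-methyl-2-[(triethylsilyl)oxy]nonyl}-3-methyloxiran-2-yl]methanol
Product: 15 (3S,5S)-12-[(4-methoxyphenyl)methoxy]-3,5-dimethyl-5-[(triethylsilyl)oxy]dodecane-1,3-diol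
Conditions: NaAlH2(OCH2CH2OMe)2, THF, 0 °C → rt; aq. NaOH work-up
Reagents that add atoms: none
Why: Regioselective epoxide reduction as in step 4, with hydride delivered to C2 and the tertiary C3–O bond left intact, so no stereocentre is touched.

Step 11
Reactants: 15 (3S,5S)-12-[(4-methoxyphenyl)methoxy]-3,5-dimethyl-5-[(triethylsilyl)oxy]dodecane-1,3-diol
Product: 16 (3S,5S)-12-[(4-methoxyphenyl)methoxy]-3,5-dimethyldodecane-1,3,5-triol
Conditions: Bu4NF, THF, 0 °C → rt
Reagents that add atoms: none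
Why: Fluoride-induced desilylation, driven by Si–F bond formation, frees the tertiary hydroxyl and leaves the PMB ether untouched.

Step 12
Reactants: 16 (3S,5S)-12-[(4-methoxyphenyl)methoxy]-3,5-dimethyldodecane-1,3,5-triol
Product: 17 (3S,5S)-12-[(4-methoxyphenyl)methoxy]-3,5-dimethyl-1-{[tri(propan-2-yl)silyl]oxy}dodecane-3,5-diol
Conditions: iPr3SiCl, imidazole, DMF, 0 °C → rt
Reagents that add atoms: chlorotri(propan-2-yl)silane, CC(C)[Si](Cl)(C(C)C)C(C)C
Why: Sterically controlled silylation, in which the bulky chlorosilane reacts only with the primary hydroxyl, triisopropylsilyl being chosen because it resists base-induced 1,5-migration to the neighbouring tertiary alkoxide in step 13.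

Step 13
Reactants: 17 (3S,5S)-12-[(4-methoxyphenyl)methoxy]-3,5-dimethyl-1-{[tri(propan-2-yl)silyl]oxy}dodecane-3,5-diol
Product: 18 O,O'-[(3S,5S)-12-[(4-methoxyphenyl)methoxy]-3,5-dimethyl-1-{[tri(propan-2-yl)silyl]oxy}dodecane-3,5-diyl]bis(hydroxylamine)
Conditions: KH, THF/DMPU, 0 °C → rt; 3,3-di-tert-butyloxaziridine, −40 °C → rt
Reagents that add atoms: 3,3-di-tert-butyloxaziridine, CC(C)(C)C1(NO1)C(C)(C)C
Why: Electrophilic amination of alkoxides, in which each potassium tert-alkoxide attacks the nitrogen of the N–H oxaziridine and the adduct collapses to the O-alkylhydroxylamine and a ketone too hindered to condense with it, no C–O bond being broken so that both centres are kept.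

Step 14
Reactants: 18 O,O'-[(3S,5S)-12-[(4-methoxyphenyl)methoxy]-3,5-dimethyl-1-{[tri(propan-2-yl)silyl]oxy}dodecane-3,5-diyl]bis(hydroxylamine)
Product: 20 (3S,5S)-5-{7-[(4-methoxyphenyl)methoxy]heptyl}-3,5-dimethyl-3-(2-{[tri(propan-2-yl)silyl]oxy}ethyl)-1,2-dioxolane, via cyclic cis-hyponitrite 19 (not isolated)
Conditions: Pb(OAc)4 (2.2 equiv), K2CO3, CH2Cl2, −78 °C, slow addition of 18 (final 0.002 M); then → rt
Reagents that add atoms: none
Why: Proposed new method: Pb(OAc)4 should take each O-alkylhydroxylamine to the alkoxynitrene level, the second nitrogen, held three atoms away, intercepts the first, and further oxidation gives the cis-hyponitrite 19 (seven-membered ring C3–O–N=N–O–C5–C4, closed head-to-head by N–N coupling); on warming, 19 loses N2 and the resulting singlet 1,3-dioxyl pair collapses to the O1–O2 bond, so the dioxolane ring closes by 7→5 contraction through radical-pair recombination. The closest known reactions are the oxidation of O-alkylhydroxylamines to dialkyl hyponitrites, the thermal loss of nitrogen from di-tert-alkyl hyponitrites, whose caged tert-alkoxyl pairs recombine in part to di-tert-alkyl peroxides, and the nitrogen extrusion of cyclic 1,2-diazenes to cyclopropanes; here the tether rules out cage escape. No stereocentre is formed, and since neither C–O bond is broken, C3 and C5 keep the configurations set in steps 9 and 3. The step needs chemoselectivity for O–O recombination over β-scission and hydrogen transfer, which is secured because C3 and C5 bear no hydrogen, because the radical pair is the same species from which a 1,2-dioxolane recloses after O–O homolysis, and because the arm oxygen carries a silyl group with no activated C–H within 1,5- or 1,6-reach of the C3 oxygen while the oxidisable PMB ether sits at the far chain end. It also needs intramolecular N–N coupling to beat oligomerisation, which high dilution and slow addition should ensure. K2CO3 removes acetic acid, which could otherwise divert 19 to ionic loss of N2O.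

Step 15
Reactants: 20 (3S,5S)-5-{7-[(4-methoxyphenyl)methoxy]heptyl}-3,5-dimethyl-3-(2-{[tri(propan-2-yl)silyl]oxy}ethyl)-1,2-dioxolane
Product: 21 7-[(3S,5S)-3,5-dimethyl-3-(2-{[tri(propan-2-yl)silyl]oxy}ethyl)-1,2-dioxolan-5-yl]heptan-1-ol
Conditions: DDQ, CH2Cl2/pH 7 phosphate buffer, 0 °C
Reagents that add atoms: none
Why: Oxidative cleavage of the 4-methoxybenzyl ether by hydride abstraction to the quinone and hydrolysis of the oxocarbenium ion, the di-tert-alkyl peroxide and the silyl ether being inert.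

Step 16
Reactants: 21 7-[(3S,5S)-3,5-dimethyl-3-(2-{[tri(propan-2-yl)silyl]oxy}ethyl)-1,2-dioxolan-5-yl]heptan-1-ol
Product: 22 7-[(3S,5S)-3,5-dimethyl-3-(2-{[tri(propan-2-yl)silyl]oxy}ethyl)-1,2-dioxolan-5-yl]heptanal
Conditions: Dess–Martin periodinane, CH2Cl2, rt
Reagents that add atoms: none
Why: Dess–Martin oxidation of the primary alcohol to the aldehyde under neutral conditions that leave the peroxide untouched.

Step 17
Reactants: 22 7-[(3S,5S)-3,5-dimethyl-3-(2-{[tri(propan-2-yl)silyl]oxy}ethyl)-1,2-dioxolan-5-yl]heptanal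
Product: 23 (2E)-9-[(3S,5S)-3,5-dimethyl-3-(2-{[tri(propan-2-yl)silyl]oxy}ethyl)-1,2-dioxolan-5-yl]non-2-enal
Conditions: Ph3P=CHCHO (1.1 equiv), toluene, 70 °C
Reagents that add atoms: (triphenylphosphoranylidene)acetaldehyde, O=CC=P(c1ccccc1)(c1ccccc1)c1ccccc1
Why: Wittig olefination with a formyl-stabilised ylide gives the (E)-enal, no trivalent phosphorus being present that could deoxygenate the peroxide and a near-stoichiometric amount of ylide limiting a second homologation.

Step 18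
Reactants: 24 (3Z)-hex-3-en-1-ol; 25 1-phenyl-1H-tetrazole-5-thiol
Product: 26 5-[(3Z)-hex-3-en-1-ylsulfanyl]-1-phenyl-1H-tetrazole
Conditions: PPh3, diisopropyl azodicarboxylate, THF, 0 °C → rt
Reagents that add atoms: none
Why: Mitsunobu thioetherification, in which the acidic tetrazole thiol displaces the activated primary alkoxyphosphonium group without touching the (Z)-alkene.

Step 19
Reactants: 26 5-[(3Z)-hex-3-en-1-ylsulfanyl]-1-phenyl-1H-tetrazole
Product: 27 5-[(3Z)-hex-3-ene-1-sulfonyl]-1-phenyl-1H-tetrazole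
Conditions: H2O2 (30% aq.), (NH4)6Mo7O24·4H2O (cat.), EtOH, 0 °C → rt
Reagents that add atoms: hydrogen peroxide, OO
Why: (NH4)6Mo7O24-catalysed sulfide oxidation, in which peroxomolybdate oxygen transfer to sulfur is much faster than epoxidation of the isolated alkene.

Step 20
Reactants: 27 5-[(3Z)-hex-3-ene-1-sulfonyl]-1-phenyl-1H-tetrazole; 23 (2E)-9-[(3S,5S)-3,5-dimethyl-3-(2-{[tri(propan-2-yl)silyl]oxy}ethyl)-1,2-dioxolan-5-yl]non-2-enal
Product: 28 (3S,5S)-3,5-dimethyl-5-[(7E,9E,12Z)-pentadeca-7,9,12-trien-1-yl]-3-(2-{[tri(propan-2-yl)silyl]oxy}ethyl)-1,2-dioxolane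
Conditions: KN(SiMe3)2, DME, −78 °C; then 23, −78 °C → rt
Reagents that add atoms: none
Why: Julia–Kocienski olefination, in which the metalated phenyltetrazolyl sulfone adds to the enal and Smiles rearrangement with loss of SO2 should give the new C9=C10 side-chain double bond with E-geometry, no enolisable carbonyl flanking the peroxide at this stage.

Step 21
Reactants: 28 (3S,5S)-3,5-dimethyl-5-[(7E,9E,12Z)-pentadeca-7,9,12-trien-1-yl]-3-(2-{[tri(propan-2-yl)silyl]oxy}ethyl)-1,2-dioxolane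
Product: 29 2-{(3S,5S)-3,5-dimethyl-5-[(7E,9E,12Z)-pentadeca-7,9,12-trien-1-yl]-1,2-dioxolan-3-yl}ethan-1-ol
Conditions: Bu4NF, THF, 0 °C → rt
Reagents that add atoms: none
Why: Fluoride-induced cleavage of the triisopropylsilyl ether, to which the peroxide and the triene are stable.

Step 22
Reactants: 29 2-{(3S,5S)-3,5-dimethyl-5-[(7E,9E,12Z)-pentadeca-7,9,12-trien-1-yl]-1,2-dioxolan-3-yl}ethan-1-ol
Product: 30 {(3R,5S)-3,5-dimethyl-5-[(7E,9E,12Z)-pentadeca-7,9,12-trien-1-yl]-1,2-dioxolan-3-yl}acetaldehyde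
Conditions: Dess–Martin periodinane, NaHCO3, CH2Cl2, 0 °C
Reagents that add atoms: none
Why: Dess–Martin oxidation buffered with NaHCO3, so that the β-peroxy aldehyde meets neither acid nor base that could trigger β-elimination of the peroxide.

Step 23
Reactants: 30 {(3R,5S)-3,5-dimethyl-5-[(7E,9E,12Z)-pentadeca-7,9,12-trien-1-yl]-1,2-dioxolan-3-yl}acetaldehyde
Product: 31 2-{(3R,5S)-3,5-dimethyl-5-[(7E,9E,12Z)-pentadeca-7,9,12-trien-1-yl]-1,2-dioxolan-3-yl}acetic acid (CNP0215994.1)
Conditions: NaClO2, NaH2PO4, 2-methylbut-2-ene, t-BuOH/H2O, 0 °C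
Reagents that add atoms: sodium chlorite, [Na+].[O-]Cl=O
Why: Pinnick oxidation, in which chlorous acid converts the aldehyde to the acid at about pH 4 and excess 2-methylbut-2-ene traps HOCl before it can add to the triene.

**Compound list**

1 | non-8-yn-1-ol | C#CCCCCCCCO | starting material
2 | 1-methoxy-4-[(non-8-yn-1-yloxy)methyl]benzene | C#CCCCCCCCOCc1ccc(OC)cc1 | intermediate
3 | dimethyl{(1E)-9-[(4-methoxyphenyl)methoxy]-2-methylnon-1-en-1-yl}alane | C[Al](C)/C=C(\C)CCCCCCCOCc1ccc(OC)cc1 | intermediate (not isolated)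
4 | lithium butyl(dimethyl){(1E)-9-[(4-methoxyphenyl)methoxy]-2-methylnon-1-en-1-yl}alanate | [Li+].CCCC[Al-](C)(C)/C=C(\C)CCCCCCCOCc1ccc(OC)cc1 | intermediate (not isolated)
5 | (2E)-10-[(4-methoxyphenyl)methoxy]-3-methyldec-2-en-1-ol | OC/C=C(\C)CCCCCCCOCc1ccc(OC)cc1 | intermediate
6 | [(2S,3S)-3-{7-[(4-methoxyphenyl)methoxy]heptyl}-3-methyloxiran-2-yl]methanol | COc1ccc(COCCCCCCC[C@]2(C)O[C@H]2CO)cc1 | intermediate
7 | (3S)-10-[(4-methoxyphenyl)methoxy]-3-methyldecane-1,3-diol | COc1ccc(COCCCCCCC[C@@](O)(C)CCO)cc1 | intermediate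
8 | (3S)-10-[(4-methoxyphenyl)methoxy]-3-methyl-1,3-bis[(triethylsilyl)oxy]decane | COc1ccc(COCCCCCCC[C@@](O[Si](CC)(CC)CC)(C)CCO[Si](CC)(CC)CC)cc1 | intermediate
9 | (3S)-10-[(4-methoxyphenyl)methoxy]-3-methyl-3-[(triethylsilyl)oxy]decanal | COc1ccc(COCCCCCCC[C@@](O[Si](CC)(CC)CC)(C)CC=O)cc1 | intermediate
10 | (4S)-11-[(4-methoxyphenyl)methoxy]-4-methyl-4-[(triethylsilyl)oxy]undec-1-yne | COc1ccc(COCCCCCCC[C@@](O[Si](CC)(CC)CC)(C)CC#C)cc1 | intermediate
11 | dimethyl{(1E,4S)-11-[(4-methoxyphenyl)methoxy]-2,4-dimethyl-4-[(triethylsilyl)oxy]undec-1-en-1-yl}alane | COc1ccc(COCCCCCCC[C@@](O[Si](CC)(CC)CC)(C)C/C(C)=C/[Al](C)C)cc1 | intermediate (not isolated)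
12 | lithium butyl(dimethyl){(1E,4S)-11-[(4-methoxyphenyl)methoxy]-2,4-dimethyl-4-[(triethylsilyl)oxy]undec-1-en-1-yl}alanate | [Li+].COc1ccc(COCCCCCCC[C@@](O[Si](CC)(CC)CC)(C)C/C(C)=C/[Al-](C)(C)CCCC)cc1 | intermediate (not isolated)
13 | (2E,5S)-12-[(4-methoxyphenyl)methoxy]-3,5-dimethyl-5-[(triethylsilyl)oxy]dodec-2-en-1-ol | COc1ccc(COCCCCCCC[C@@](O[Si](CC)(CC)CC)(C)C/C(C)=C/CO)cc1 | intermediate
14 | [(2R,3R)-3-{(2S)-9-[(4-methoxyphenyl)methoxy]-2-methyl-2-[(triethylsilyl)oxy]nonyl}-3-methyloxiran-2-yl]methanol | COc1ccc(COCCCCCCC[C@@](O[Si](CC)(CC)CC)(C)C[C@@]2(C)O[C@@H]2CO)cc1 | intermediate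
15 | (3S,5S)-12-[(4-methoxyphenyl)methoxy]-3,5-dimethyl-5-[(triethylsilyl)oxy]dodecane-1,3-diol | COc1ccc(COCCCCCCC[C@@](O[Si](CC)(CC)CC)(C)C[C@](C)(CCO)O)cc1 | intermediate
16 | (3S,5S)-12-[(4-methoxyphenyl)methoxy]-3,5-dimethyldodecane-1,3,5-triol | COc1ccc(COCCCCCCC[C@@](O)(C)C[C@](C)(CCO)O)cc1 | intermediate
17 | (3S,5S)-12-[(4-methoxyphenyl)methoxy]-3,5-dimethyl-1-{[tri(propan-2-yl)silyl]oxy}dodecane-3,5-diol | COc1ccc(COCCCCCCC[C@@](O)(C)C[C@](C)(CCO[Si](C(C)C)(C(C)C)C(C)C)O)cc1 | intermediate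
18 | O,O'-[(3S,5S)-12-[(4-methoxyphenyl)methoxy]-3,5-dimethyl-1-{[tri(propan-2-yl)silyl]oxy}dodecane-3,5-diyl]bis(hydroxylamine) | COc1ccc(COCCCCCCC[C@@](ON)(C)C[C@](C)(CCO[Si](C(C)C)(C(C)C)C(C)C)ON)cc1 | intermediate
19 | (5S,7S)-5-{7-[(4-methoxyphenyl)methoxy]heptyl}-5,7-dimethyl-7-(2-{[tri(propan-2-yl)silyl]oxy}ethyl)-6,7-dihydro-5H-1,4,2,3-dioxadiazepine (cis-hyponitrite bridging the C3 and C5 oxygens) | COc1ccc(COCCCCCCC[C@@]2(C)C[C@](C)(CCO[Si](C(C)C)(C(C)C)C(C)C)O/N=N\O2)cc1 | intermediate (not isolated)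
20 | (3S,5S)-5-{7-[(4-methoxyphenyl)methoxy]heptyl}-3,5-dimethyl-3-(2-{[tri(propan-2-yl)silyl]oxy}ethyl)-1,2-dioxolane | COc1ccc(COCCCCCCC[C@@]2(C)C[C@](C)(CCO[Si](C(C)C)(C(C)C)C(C)C)OO2)cc1 | intermediate
21 | 7-[(3S,5S)-3,5-dimethyl-3-(2-{[tri(propan-2-yl)silyl]oxy}ethyl)-1,2-dioxolan-5-yl]heptan-1-ol | OCCCCCCC[C@@]1(C)C[C@](C)(CCO[Si](C(C)C)(C(C)C)C(C)C)OO1 | intermediate
22 | 7-[(3S,5S)-3,5-dimethyl-3-(2-{[tri(propan-2-yl)silyl]oxy}ethyl)-1,2-dioxolan-5-yl]heptanal | O=CCCCCCC[C@@]1(C)C[C@](C)(CCO[Si](C(C)C)(C(C)C)C(C)C)OO1 | intermediate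
23 | (2E)-9-[(3S,5S)-3,5-dimethyl-3-(2-{[tri(propan-2-yl)silyl]oxy}ethyl)-1,2-dioxolan-5-yl]non-2-enal | O=C/C=C/CCCCCC[C@@]1(C)C[C@](C)(CCO[Si](C(C)C)(C(C)C)C(C)C)OO1 | intermediate
24 | (3Z)-hex-3-en-1-ol | CC/C=C\CCO | starting material
25 | 1-phenyl-1H-tetrazole-5-thiol | SC1=NN=NN1c1ccccc1 | starting material
26 | 5-[(3Z)-hex-3-en-1-ylsulfanyl]-1-phenyl-1H-tetrazole | CC/C=C\CCSC1=NN=NN1c1ccccc1 | intermediate
27 | 5-[(3Z)-hex-3-ene-1-sulfonyl]-1-phenyl-1H-tetrazole | CC/C=C\CCS(=O)(=O)C1=NN=NN1c1ccccc1 | intermediate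
28 | (3S,5S)-3,5-dimethyl-5-[(7E,9E,12Z)-pentadeca-7,9,12-trien-1-yl]-3-(2-{[tri(propan-2-yl)silyl]oxy}ethyl)-1,2-dioxolane | CC/C=C\C/C=C/C=C/CCCCCC[C@@]1(C)C[C@](C)(CCO[Si](C(C)C)(C(C)C)C(C)C)OO1 | intermediate
29 | 2-{(3S,5S)-3,5-dimethyl-5-[(7E,9E,12Z)-pentadeca-7,9,12-trien-1-yl]-1,2-dioxolan-3-yl}ethan-1-ol | CC/C=C\C/C=C/C=C/CCCCCC[C@@]1(C)C[C@](C)(CCO)OO1 | intermediate
30 | {(3R,5S)-3,5-dimethyl-5-[(7E,9E,12Z)-pentadeca-7,9,12-trien-1-yl]-1,2-dioxolan-3-yl}acetaldehyde | CC/C=C\C/C=C/C=C/CCCCCC[C@@]1(C)C[C@](C)(CC=O)OO1 | intermediate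
31 | 2-{(3R,5S)-3,5-dimethyl-5-[(7E,9E,12Z)-pentadeca-7,9,12-trien-1-yl]-1,2-dioxolan-3-yl}acetic acid | CC/C=C\C/C=C/C=C/CCCCCC[C@@]1(C)C[C@](C)(CC(=O)O)OO1 | target

**Step count**

Total: 23 steps. Longest linear sequence: 21 steps (1 → 31 through steps 1–17 and 20–23); steps 18 and 19 prepare sulfone 27.

**Steps most likely to fail**

Step 14. What may go wrong: intermolecular N–N coupling to oligomeric hyponitrites, or fragmentation and hydrogen transfer of the alkoxyl radical pair outrunning O–O recombination. The fallback builds the two peroxide C–O bonds by two-electron chemistry and sets out from 13. Epoxidation with the Ti(OiPr)4/L-(+)-tartrate catalyst would give the epimeric epoxy alcohol [(2S,3S)-3-{(2S)-9-[(4-methoxyphenyl)methoxy]-2-methyl-2-[(triethylsilyl)oxy]nonyl}-3-methyloxiran-2-yl]methanol F1, and NaAlH2(OCH2CH2OMe)2 would reduce it to (3R,5S)-12-[(4-methoxyphenyl)methoxy]-3,5-dimethyl-5-[(triethylsilyl)oxy]dodecane-1,3-diol F2. Tosylation of the primary hydroxyl and closure by the tertiary alkoxide (n-BuLi, TsCl, then n-BuLi, THF) would give the oxetane (2R)-2-{(2S)-9-[(4-methoxyphenyl)methoxy]-2-methyl-2-[(triethylsilyl)oxy]nonyl}-2-methyloxetane F3. Lewis-acid-promoted perhydrolysis (ethereal H2O2, Me3SiOSO2CF3 cat., −78 → 0 °C) opens such oxetanes at the tertiary carbon with inversion and would give (3S,5S)-3-hydroperoxy-12-[(4-methoxyphenyl)methoxy]-3,5-dimethyl-5-[(triethylsilyl)oxy]dodecan-1-ol F4, now with the C3 configuration of the target. Acid (TsOH, CH2Cl2) would ionise the tertiary C5 silyl ether, and capture of the cation by the hydroperoxide (acid-catalysed alkylation of a hydroperoxide by a tertiary carbinol) would close the ring to 2-[(3S,5S)-5-{7-[(4-methoxyphenyl)methoxy]heptyl}-3,5-dimethyl-1,2-dioxolan-3-yl]ethan-1-ol F5, formed together with its C5 epimer 2-[(3S,5R)-5-{7-[(4-methoxyphenyl)methoxy]heptyl}-3,5-dimethyl-1,2-dioxolan-3-yl]ethan-1-ol F6. The two are diastereomers and would be separated by chromatography. Silylation of F5 (iPr3SiCl, imidazole) comes back to the route at 20. This sequence gives up control of C5, which is why it is only the reserve.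

Step 13. What may go wrong: incomplete amination of the hindered dialkoxide (the second alkoxide reacting poorly next to the first N–H), or base-induced silyl migration from the primary to the neighbouring tertiary oxygen. The fallback aminates one oxygen at a time, using the differentiation already present in 15, from which it sets out. Silylation (iPr3SiCl, imidazole) would give (3S,5S)-12-[(4-methoxyphenyl)methoxy]-3,5-dimethyl-5-[(triethylsilyl)oxy]-1-{[tri(propan-2-yl)silyl]oxy}dodecan-3-ol F7. Amination of its single potassium alkoxide (KH, then 3,3-di-tert-butyloxaziridine) would give O-[(3S,5S)-12-[(4-methoxyphenyl)methoxy]-3,5-dimethyl-5-[(triethylsilyl)oxy]-1-{[tri(propan-2-yl)silyl]oxy}dodecan-3-yl]hydroxylamine F8. Selective removal of the triethylsilyl group (HF·pyridine, pyridine, THF, 0 °C) would give (3S,5S)-3-(aminooxy)-12-[(4-methoxyphenyl)methoxy]-3,5-dimethyl-1-{[tri(propan-2-yl)silyl]oxy}dodecan-5-ol F9, and a second mono-alkoxide amination of F9 comes back to the route at 18.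

Step 20. What may go wrong: poor E/Z selectivity at the new C9=C10 side-chain double bond, or base-induced isomerisation of the skipped diene. The fallback forms the same bond by a Wittig reaction and corrects the geometry afterwards; it sets out from 24 and 23. Iodination of 24 (I2, PPh3, imidazole) would give (3Z)-1-iodohex-3-ene F10, and heating with PPh3 in MeCN the salt [(3Z)-hex-3-en-1-yl](triphenyl)phosphonium iodide F11. Its ylide (NaN(SiMe3)2, THF, −78 °C) with enal 23 should give mainly (3S,5S)-3,5-dimethyl-5-[(7E,9Z,12Z)-pentadeca-7,9,12-trien-1-yl]-3-(2-{[tri(propan-2-yl)silyl]oxy}ethyl)-1,2-dioxolane F12. Iodine-catalysed equilibration (I2 cat., CH2Cl2, daylight) of the conjugated diene, which isomerises much faster than the isolated (Z)-alkene, comes back to the route at 28.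

**Further compounds**

F1 | step 14 | [(2S,3S)-3-{(2S)-9-[(4-methoxyphenyl)methoxy]-2-methyl-2-[(triethylsilyl)oxy]nonyl}-3-methyloxiran-2-yl]methanol | COc1ccc(COCCCCCCC[C@@](O[Si](CC)(CC)CC)(C)C[C@]2(C)O[C@H]2CO)cc1
F2 | step 14 | (3R,5S)-12-[(4-methoxyphenyl)methoxy]-3,5-dimethyl-5-[(triethylsilyl)oxy]dodecane-1,3-diol | COc1ccc(COCCCCCCC[C@@](O[Si](CC)(CC)CC)(C)C[C@@](C)(CCO)O)cc1
F3 | step 14 | (2R)-2-{(2S)-9-[(4-methoxyphenyl)methoxy]-2-methyl-2-[(triethylsilyl)oxy]nonyl}-2-methyloxetane | COc1ccc(COCCCCCCC[C@@](O[Si](CC)(CC)CC)(C)C[C@@]2(C)CCO2)cc1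
F4 | step 14 | (3S,5S)-3-hydroperoxy-12-[(4-methoxyphenyl)methoxy]-3,5-dimethyl-5-[(triethylsilyl)oxy]dodecan-1-ol | COc1ccc(COCCCCCCC[C@@](O[Si](CC)(CC)CC)(C)C[C@](C)(CCO)OO)cc1
F5 | step 14 | 2-[(3S,5S)-5-{7-[(4-methoxyphenyl)methoxy]heptyl}-3,5-dimethyl-1,2-dioxolan-3-yl]ethan-1-ol | COc1ccc(COCCCCCCC[C@@]2(C)C[C@](C)(CCO)OO2)cc1
F6 | step 14 | 2-[(3S,5R)-5-{7-[(4-methoxyphenyl)methoxy]heptyl}-3,5-dimethyl-1,2-dioxolan-3-yl]ethan-1-ol | COc1ccc(COCCCCCCC[C@]2(C)C[C@](C)(CCO)OO2)cc1
F7 | step 13 | (3S,5S)-12-[(4-methoxyphenyl)methoxy]-3,5-dimethyl-5-[(triethylsilyl)oxy]-1-{[tri(propan-2-yl)silyl]oxy}dodecan-3-ol | COc1ccc(COCCCCCCC[C@@](O[Si](CC)(CC)CC)(C)C[C@](C)(CCO[Si](C(C)C)(C(C)C)C(C)C)O)cc1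
F8 | step 13 | O-[(3S,5S)-12-[(4-methoxyphenyl)methoxy]-3,5-dimethyl-5-[(triethylsilyl)oxy]-1-{[tri(propan-2-yl)silyl]oxy}dodecan-3-yl]hydroxylamine | COc1ccc(COCCCCCCC[C@@](O[Si](CC)(CC)CC)(C)C[C@](C)(CCO[Si](C(C)C)(C(C)C)C(C)C)ON)cc1
F9 | step 13 | (3S,5S)-3-(aminooxy)-12-[(4-methoxyphenyl)methoxy]-3,5-dimethyl-1-{[tri(propan-2-yl)silyl]oxy}dodecan-5-ol | COc1ccc(COCCCCCCC[C@@](O)(C)C[C@](C)(CCO[Si](C(C)C)(C(C)C)C(C)C)ON)cc1
F10 | step 20 | (3Z)-1-iodohex-3-ene | CC/C=C\CCI
F11 | step 20 | [(3Z)-hex-3-en-1-yl](triphenyl)phosphonium iodide | CC/C=C\CC[P+](c1ccccc1)(c1ccccc1)c1ccccc1.[I-]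
F12 | step 20 | (3S,5S)-3,5-dimethyl-5-[(7E,9Z,12Z)-pentadeca-7,9,12-trien-1-yl]-3-(2-{[tri(propan-2-yl)silyl]oxy}ethyl)-1,2-dioxolane | CC/C=C\C/C=C\C=C\CCCCCC[C@@]1(C)C[C@](C)(CCO[Si](C(C)C)(C(C)C)C(C)C)OO1
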